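**Retrosynthetic overview**

1. Agrimol F ⇒ last bond ring B carbon–CH2(ring C): quinone-methide alkylation of the A–CH2–B butanoyl ketone by the ring C Mannich base. The ring B butanoyl group is put on one step earlier (Houben–Hoesch), so only one ring B carbon is left for the coupling.
2. A–CH2–B ⇒ ring A is built on the propanoate arm of a tris(benzyloxy) ring B: ester enolate + 4-methoxy-3,6-dimethyl-2-pyranone, forming the bond between ring A carbons 1 and 2 (acylation by the lactone carbonyl) and the bond between ring A carbons 5 and 6 (Claisen closure).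
3. Feature used: ring A, numbered from the carbon that carries the CH2 arm (carbon 1 arm, carbon 2 OH, carbon 3 CH3, carbon 4 OCH3, carbon 5 acetyl, carbon 6 OH), has its methoxyl between the C-methyl and the acetyl-bearing carbon and para to the arm carbon. Carbons 2 to 5 with these three substituents are the eight carbons and the oxygen pattern of the pyranone, so no selective O-methylation is needed at this hindered position.
4. Ring C (same pattern, butanoyl) ⇒ 2-methylphloroglucinol: formyl group at the future bridge carbon, O-methylation para to it, butanoylation of the last ring carbon, reductive amination to the Mannich base.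
5. Ring order: rings B and C come from phloroglucinol and 2-methylphloroglucinol; ring A is the only ring formed (step 8).

Key step: step 8

Remark (assumption): anionic species are drawn in their simplest form (13 as the O-bound bromomagnesium enolate of undefined geometry, 14 as the neutral racemic keto ester although it is present as a magnesium enolate); 1, 6, 10 and 19 are taken as commercial.

**Route**

Step 1
Reactants: 1 4-hydroxy-6-methyl-2H-pyran-2-one
Product: 3 4-hydroxy-6-methyl-3-[(phenylsulfanyl)methyl]-2H-pyran-2-one, via methylidene pyrandione 2 (not isolated)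
Conditions: (CH2O)n, PhSH, piperidine (cat.), AcOH (cat.), EtOH, 60 °C
Reagents that add atoms: formaldehyde (as paraformaldehyde) C=O; thiophenol Sc1ccccc1
Why: Knoevenagel condensation at C3 gives the methylidene dione 2, which the thiol traps at once by thia-Michael addition, so that no second pyranone adds and carbon (not oxygen) is alkylated.

Step 2
Reactants: 3 4-hydroxy-6-methyl-3-[(phenylsulfanyl)methyl]-2H-pyran-2-one
Product: 4 4-hydroxy-3,6-dimethyl-2H-pyran-2-one
Conditions: Raney Ni, EtOH, reflux
Reagents that add atoms: none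
Why: Reductive desulfurization (C–S hydrogenolysis) leaves the C3 methyl group, which avoids the O/C mixtures of a direct methylation with MeI.

Step 3
Reactants: 4 4-hydroxy-3,6-dimethyl-2H-pyran-2-one
Product: 5 4-methoxy-3,6-dimethyl-2H-pyran-2-one
Conditions: Me2SO4, K2CO3, acetone, reflux
Reagents that add atoms: dimethyl sulfate COS(=O)(=O)OC
Why: Williamson-type O-methylation of the vinylogous acid is expected at the C4 oxygen, as with the 3-unsubstituted pyranone, to give the 4-methoxy-2-pyranone and not the 2-methoxy-4-pyranone.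

Step 4
Reactants: 6 phloroglucinol (benzene-1,3,5-triol)
Product: 7 1,3,5-tris(benzyloxy)benzene
Conditions: BnBr, K2CO3, DMF, 60 °C
Reagents that add atoms: benzyl bromide BrCc1ccccc1
Why: Threefold Williamson etherification of the phenoxide in a polar aprotic solvent; C-benzylated by-products are expected to be minor and removable by crystallisation.

Step 5
Reactants: 7 1,3,5-tris(benzyloxy)benzene
Product: 9 2,4,6-tris(benzyloxy)benzaldehyde, via iminium chloride 8 (not isolated)
Conditions: POCl3, DMF, 0 → 60 °C; then H2O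
Reagents that add atoms: N,N-dimethylformamide CN(C)C=O; water O
Why: Vilsmeier–Haack formylation of the very electron-rich arene, whose three ring carbons are equivalent; iminium salt 8 is hydrolysed on aqueous work-up.

Step 6
Reactants: 9 2,4,6-tris(benzyloxy)benzaldehyde; 10 trimethyl phosphonoacetate
Product: 11 methyl (2E)-3-[2,4,6-tris(benzyloxy)phenyl]prop-2-enoate
Conditions: NaH, THF, 0 → 50 °C
Reagents that add atoms: none
Why: Horner–Wadsworth–Emmons olefination of the non-enolisable aldehyde with the stabilised phosphonate anion should give the E-cinnamate.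

Step 7
Reactants: 11 methyl (2E)-3-[2,4,6-tris(benzyloxy)phenyl]prop-2-enoate
Product: 12 methyl 3-[2,4,6-tris(benzyloxy)phenyl]propanoate
Conditions: NaBH4, NiCl2·6H2O (0.2 equiv), MeOH–THF, 0 °C
Reagents that add atoms: none
Why: Conjugate reduction of the cinnamate C=C over nickel boride formed from NiCl2 and NaBH4 (heterogeneous hydrogenation), under which benzyl ethers and the ester should be kept.

Step 8
Reactants: 12 methyl 3-[2,4,6-tris(benzyloxy)phenyl]propanoate; 5 4-methoxy-3,6-dimethyl-2H-pyran-2-one
Product: 15 1-[2,4-dihydroxy-6-methoxy-5-methyl-3-[[2,4,6-tris(benzyloxy)phenyl]methyl]phenyl]ethan-1-one, via bromomagnesium enolate 13 (not isolated), via open-chain diketo ester 14 (not isolated)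
Conditions: LiN(iPr)2 (1.05 equiv), THF, −78 °C; MgBr2·OEt2; then 5, −78 °C → rt; then Mg(OMe)2 (3 equiv), MeOH, 65 °C; aq. HCl
Reagents that add atoms: none
Why: Proposed new method: enolate 13 adds to the lactone carbonyl (C2) of 5 and the adduct collapses with loss of the ring enolate oxygen, which forms the bond between carbons 1 and 2 of ring A and frees the acetyl group as its enolate in chain 14; the acetyl-flanked CH2 of 14 then attacks the ester carbonyl in a Claisen closure that forms the bond between carbons 5 and 6 of ring A, and loss of methoxide with enolisation gives the arene, the enol ether surviving as the aryl methyl ether. The closest known reactions are the opening of 4-methoxy-2-pyranones at C2 by carbanions and alkoxides and the Mg(OMe)2-mediated Claisen cyclisation of 3,5,7-tricarbonyl esters to acylphloroglucinols; their union with an ester enolate as a one-flask benzannulation has no direct precedent. Ring A closes in the 6-(enolexo)-exo-trig mode, helped because the C4=C5 double bond of 14 comes from the ring and holds the two chain ends cis (E by the sequence rule). No stereocentre is left, since C2 of 14 becomes an aromatic carbon. Carbonyl addition must outrun proton transfer from the 6-methyl group and conjugate addition at C6, for which the covalent, Lewis-acidic magnesium enolate at low temperature is chosen; Claisen must win over aldol closure, which the arm secures because the aldol product would carry a quaternary carbon, cannot aromatise and reverts.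

Step 9
Reactants: 15 1-[2,4-dihydroxy-6-methoxy-5-methyl-3-[[2,4,6-tris(benzyloxy)phenyl]methyl]phenyl]ethan-1-one
Product: 16 1-[2,4-dihydroxy-6-methoxy-5-methyl-3-[(2,4,6-trihydroxyphenyl)methyl]phenyl]ethan-1-one
Conditions: H2 (1 atm), 10% Pd/C, EtOAc–MeOH, rt
Reagents that add atoms: none
Why: Hydrogenolysis of the three benzyl ethers over palladium; the chelated aryl ketone, the aryl methyl ether and the diarylmethane should be inert at one atmosphere and room temperature.

Step 10
Reactants: 16 1-[2,4-dihydroxy-6-methoxy-5-methyl-3-[(2,4,6-trihydroxyphenyl)methyl]phenyl]ethan-1-one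
Product: 18 1-[3-[(3-acetyl-2,6-dihydroxy-4-methoxy-5-methylphenyl)methyl]-2,4,6-trihydroxyphenyl]butan-1-one, via ketiminium chloride 17 (not isolated)
Conditions: PrCN, ZnCl2, HCl (g), Et2O–dioxane, 0 °C → rt; then H2O, 80 °C
Reagents that add atoms: butanenitrile CCCC#N; water O
Why: Houben–Hoesch acylation: the activated nitrile attacks one of the two equivalent free carbons of the phloroglucinol ring B, the ketiminium salt 17 prevents a second acylation and is hydrolysed to the ketone, and ring A has no free carbon.

Step 11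
Reactants: 19 2-methylbenzene-1,3,5-triol (2-methylphloroglucinol)
Product: 21 2,4,6-trihydroxy-3-methylbenzaldehyde, via iminium chloride 20 (not isolated)
Conditions: POCl3, DMF, EtOAc, 0 °C → rt; then H2O, 50 °C
Reagents that add atoms: N,N-dimethylformamide CN(C)C=O; water O
Why: Vilsmeier–Haack formylation of the phloroglucinol, whose two free ring carbons are equivalent, so a single aldehyde results; the formyl carbon is the future bridge carbon of ring C.

Step 12
Reactants: 21 2,4,6-trihydroxy-3-methylbenzaldehyde
Product: 22 2,6-dihydroxy-4-methoxy-3-methylbenzaldehyde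
Conditions: MeI (1.05 equiv), NaHCO3, DMF, 40 °C
Reagents that add atoms: iodomethane CI
Why: Selective Williamson O-methylation: the hydroxyl para to the formyl group is the most acidic (vinylogous acid) and is not flanked by the carbonyl, so one equivalent of MeI with a weak base should methylate it alone, which places the methoxyl between the C-methyl group and the last free ring carbon.

Step 13
Reactants: 22 2,6-dihydroxy-4-methoxy-3-methylbenzaldehyde
Product: 23 3-butanoyl-2,6-dihydroxy-4-methoxy-5-methylbenzaldehyde
Conditions: PrCO2H, BF3·OEt2, 70 °C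
Reagents that add atoms: butanoic acid CCCC(=O)O
Why: Friedel–Crafts acylation at the single remaining ring carbon, which is ortho or para to all three oxygen substituents; formyl- and acyl-phloroglucinols accept a further acyl group under these conditions and BF3 should not cleave the aryl methyl ether.

Step 14
Reactants: 23 3-butanoyl-2,6-dihydroxy-4-methoxy-5-methylbenzaldehyde
Product: 25 1-[3-[(dimethylamino)methyl]-2,4-dihydroxy-6-methoxy-5-methylphenyl]butan-1-one, via iminium acetate 24 (not isolated)
Conditions: Me2NH (2 M in THF), NaBH(OAc)3, AcOH, DCE, rt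
Reagents that add atoms: dimethylamine CNC
Why: Reductive amination: the aldehyde condenses with Me2NH to iminium 24, which NaBH(OAc)3 reduces while the hydrogen-bonded, hindered aryl ketone is left, giving the phenolic Mannich base directly.

Step 15
Reactants: 18 1-[3-[(3-acetyl-2,6-dihydroxy-4-methoxy-5-methylphenyl)methyl]-2,4,6-trihydroxyphenyl]butan-1-one; 25 1-[3-[(dimethylamino)methyl]-2,4-dihydroxy-6-methoxy-5-methylphenyl]butan-1-one
Product: 27 Agrimol F (1-[3-[(3-acetyl-2,6-dihydroxy-4-methoxy-5-methylphenyl)methyl]-5-[(3-butanoyl-2,6-dihydroxy-4-methoxy-5-methylphenyl)methyl]-2,4,6-trihydroxyphenyl]butan-1-one), via quinone methide 26 (not isolated)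
Conditions: 1,4-dioxane, 100 °C, Ar
Reagents that add atoms: none
Why: Mannich-base alkylation through an ortho-quinone methide: thermal loss of Me2NH from 25 gives 26, which is attacked in a conjugate (Friedel–Crafts-type) addition by the only unsubstituted ring carbon present, that of ring B in 18, and tautomerisation restores both arenes.

**Compound list**

1 | 4-hydroxy-6-methyl-2H-pyran-2-one | CC1=CC(O)=CC(=O)O1 | starting material
2 | 6-methyl-3-methylidene-2H-pyran-2,4(3H)-dione | CC1=CC(=O)C(=C)C(=O)O1 | intermediate (not isolated)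
3 | 4-hydroxy-6-methyl-3-[(phenylsulfanyl)methyl]-2H-pyran-2-one | CC1=CC(O)=C(CSc2ccccc2)C(=O)O1 | intermediate
4 | 4-hydroxy-3,6-dimethyl-2H-pyran-2-one | CC1=CC(O)=C(C)C(=O)O1 | intermediate
5 | 4-methoxy-3,6-dimethyl-2H-pyran-2-one | COC1=C(C)C(=O)OC(C)=C1 | intermediate
6 | phloroglucinol (benzene-1,3,5-triol) | Oc1cc(O)cc(O)c1 | starting material
7 | 1,3,5-tris(benzyloxy)benzene | c1ccc(COc2cc(OCc3ccccc3)cc(OCc3ccccc3)c2)cc1 | intermediate
8 | dimethyl[[2,4,6-tris(benzyloxy)phenyl]methylidene]azanium chloride | C[N+](C)=Cc1c(OCc2ccccc2)cc(OCc2ccccc2)cc1OCc1ccccc1.[Cl-] | intermediate (not isolated)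
9 | 2,4,6-tris(benzyloxy)benzaldehyde | O=Cc1c(OCc2ccccc2)cc(OCc2ccccc2)cc1OCc1ccccc1 | intermediate
10 | trimethyl phosphonoacetate | COC(=O)CP(=O)(OC)OC | starting material
11 | methyl (2E)-3-[2,4,6-tris(benzyloxy)phenyl]prop-2-enoate | COC(=O)/C=C/c1c(OCc2ccccc2)cc(OCc2ccccc2)cc1OCc1ccccc1 | intermediate
12 | methyl 3-[2,4,6-tris(benzyloxy)phenyl]propanoate | COC(=O)CCc1c(OCc2ccccc2)cc(OCc2ccccc2)cc1OCc1ccccc1 | intermediate
13 | bromo[[1-methoxy-3-[2,4,6-tris(benzyloxy)phenyl]prop-1-en-1-yl]oxy]magnesium (enolate of 12) | COC(O[Mg]Br)=CCc1c(OCc2ccccc2)cc(OCc2ccccc2)cc1OCc1ccccc1 | intermediate (not isolated)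
14 | methyl (4E)-5-methoxy-4-methyl-3,7-dioxo-2-[[2,4,6-tris(benzyloxy)phenyl]methyl]oct-4-enoate (racemic at C2) | COC(=O)C(Cc1c(OCc2ccccc2)cc(OCc2ccccc2)cc1OCc1ccccc1)C(=O)/C(C)=C(/OC)CC(C)=O | intermediate (not isolated)
15 | 1-[2,4-dihydroxy-6-methoxy-5-methyl-3-[[2,4,6-tris(benzyloxy)phenyl]methyl]phenyl]ethan-1-one | CC(=O)c1c(O)c(Cc2c(OCc3ccccc3)cc(OCc3ccccc3)cc2OCc2ccccc2)c(O)c(C)c1OC | intermediate
16 | 1-[2,4-dihydroxy-6-methoxy-5-methyl-3-[(2,4,6-trihydroxyphenyl)methyl]phenyl]ethan-1-one | CC(=O)c1c(O)c(Cc2c(O)cc(O)cc2O)c(O)c(C)c1OC | intermediate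
17 | 1-[3-[(3-acetyl-2,6-dihydroxy-4-methoxy-5-methylphenyl)methyl]-2,4,6-trihydroxyphenyl]butan-1-iminium chloride | CCCC(=[NH2+])c1c(O)cc(O)c(Cc2c(O)c(C)c(OC)c(C(C)=O)c2O)c1O.[Cl-] | intermediate (not isolated)
18 | 1-[3-[(3-acetyl-2,6-dihydroxy-4-methoxy-5-methylphenyl)methyl]-2,4,6-trihydroxyphenyl]butan-1-one | CCCC(=O)c1c(O)cc(O)c(Cc2c(O)c(C)c(OC)c(C(C)=O)c2O)c1O | intermediate
19 | 2-methylbenzene-1,3,5-triol | Cc1c(O)cc(O)cc1O | starting material
20 | dimethyl[(2,4,6-trihydroxy-3-methylphenyl)methylidene]azanium chloride | C[N+](C)=Cc1c(O)cc(O)c(C)c1O.[Cl-] | intermediate (not isolated)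
21 | 2,4,6-trihydroxy-3-methylbenzaldehyde | Cc1c(O)cc(O)c(C=O)c1O | intermediate
22 | 2,6-dihydroxy-4-methoxy-3-methylbenzaldehyde | COc1cc(O)c(C=O)c(O)c1C | intermediate
23 | 3-butanoyl-2,6-dihydroxy-4-methoxy-5-methylbenzaldehyde | CCCC(=O)c1c(O)c(C=O)c(O)c(C)c1OC | intermediate
24 | [(3-butanoyl-2,6-dihydroxy-4-methoxy-5-methylphenyl)methylidene]dimethylazanium acetate | CCCC(=O)c1c(O)c(C=[N+](C)C)c(O)c(C)c1OC.CC(=O)[O-] | intermediate (not isolated)
25 | 1-[3-[(dimethylamino)methyl]-2,4-dihydroxy-6-methoxy-5-methylphenyl]butan-1-one | CCCC(=O)c1c(O)c(CN(C)C)c(O)c(C)c1OC | intermediate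
26 | 4-butanoyl-5-hydroxy-3-methoxy-2-methyl-6-methylidenecyclohexa-2,4-dien-1-one | C=C1C(=O)C(C)=C(OC)C(C(=O)CCC)=C1O | intermediate (not isolated)
27 | Agrimol F, 1-[3-[(3-acetyl-2,6-dihydroxy-4-methoxy-5-methylphenyl)methyl]-5-[(3-butanoyl-2,6-dihydroxy-4-methoxy-5-methylphenyl)methyl]-2,4,6-trihydroxyphenyl]butan-1-one | CCCC(=O)c1c(O)c(Cc2c(O)c(C)c(OC)c(C(C)=O)c2O)c(O)c(Cc2c(O)c(C)c(OC)c(C(=O)CCC)c2O)c1O | target

**Step count**

Total: 15 steps. Longest linear sequence: 8 steps (steps 4, 5, 6, 7, 8, 9, 10, 15).

**Steps most likely to fail**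

1. Step 8 (Proposed new method). What may go wrong: proton transfer from the 6-methyl group of 5 to the enolate, conjugate addition at C6, or arrest at the open-chain stage with retro-Claisen cleavage by methoxide instead of ring closure. The fallback uses only known reactions (Friedel–Crafts acylation, reductive amination, Mannich-base alkylation); it sets out from 22 and comes back to the route at 16. Aldehyde 22 would be acetylated at its one free ring carbon (AcOH, BF3·OEt2, 70 °C) to 3-acetyl-2,6-dihydroxy-4-methoxy-5-methylbenzaldehyde F1. Reductive amination (Me2NH, NaBH(OAc)3, DCE), passing through [(3-acetyl-2,6-dihydroxy-4-methoxy-5-methylphenyl)methylidene]dimethylazanium acetate F2, would give the ring A Mannich base 1-[3-[(dimethylamino)methyl]-2,4-dihydroxy-6-methoxy-5-methylphenyl]ethan-1-one F3. Heating F3 with a fivefold excess of phloroglucinol 6 in dioxane would release the quinone methide 4-acetyl-5-hydroxy-3-methoxy-2-methyl-6-methylidenecyclohexa-2,4-dien-1-one F4, which C-alkylates 6 once and gives 16; steps 10 and 15 then follow unchanged.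

2. Step 15. What may go wrong: self-condensation of the quinone methide and re-addition of the amine may compete with C-alkylation of the crowded, acyl-deactivated ring B carbon, and at 100 °C the methylene bridge already present may exchange between rings. The fallback forms the bridge before ring B carries its butanoyl group, when that ring is far more nucleophilic; it sets out from 16 and 25 and comes back at 27. Mannich base 25, added slowly to an excess of 16 (dioxane, 60 °C), would give through 26 the trimer 1-[3-[[3-[(3-acetyl-2,6-dihydroxy-4-methoxy-5-methylphenyl)methyl]-2,4,6-trihydroxyphenyl]methyl]-2,4-dihydroxy-6-methoxy-5-methylphenyl]butan-1-one F5. Houben–Hoesch acylation of the one remaining ring B carbon (PrCN, ZnCl2, HCl) would give 1-[3-[(3-acetyl-2,6-dihydroxy-4-methoxy-5-methylphenyl)methyl]-5-[(3-butanoyl-2,6-dihydroxy-4-methoxy-5-methylphenyl)methyl]-2,4,6-trihydroxyphenyl]butan-1-iminium chloride F6, which is hydrolysed to 27.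

3. Step 10. What may go wrong: ipso protonation of the phloroglucinol ring under HCl/ZnCl2 or during the hot aqueous hydrolysis may cleave and redistribute the diarylmethane bridge, and the polyphenol may convert incompletely for lack of solubility. The fallback acylates at the benzyl ether stage; it sets out from 15 and comes back at 18. Ketone 15 would be acylated on ring B with butanoic acid and (CF3CO)2O (CH2Cl2, 0 °C → rt; Friedel–Crafts acylation by the mixed anhydride), followed by brief K2CO3/MeOH to return any O-acylated phenol of ring A, to give 1-[3-[(3-acetyl-2,6-dihydroxy-4-methoxy-5-methylphenyl)methyl]-2,4,6-tris(benzyloxy)phenyl]butan-1-one F7. Hydrogenolysis (H2, 10% Pd/C) would then give 18.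

**Further compounds**

F1 | step 8 | 3-acetyl-2,6-dihydroxy-4-methoxy-5-methylbenzaldehyde | CC(=O)c1c(O)c(C=O)c(O)c(C)c1OC
F2 | step 8 | [(3-acetyl-2,6-dihydroxy-4-methoxy-5-methylphenyl)methylidene]dimethylazanium acetate | CC(=O)c1c(O)c(C=[N+](C)C)c(O)c(C)c1OC.CC(=O)[O-]
F3 | step 8 | 1-[3-[(dimethylamino)methyl]-2,4-dihydroxy-6-methoxy-5-methylphenyl]ethan-1-one | CC(=O)c1c(O)c(CN(C)C)c(O)c(C)c1OC
F4 | step 8 | 4-acetyl-5-hydroxy-3-methoxy-2-methyl-6-methylidenecyclohexa-2,4-dien-1-one | C=C1C(=O)C(C)=C(OC)C(C(C)=O)=C1O
F5 | step 15 | 1-[3-[[3-[(3-acetyl-2,6-dihydroxy-4-methoxy-5-methylphenyl)methyl]-2,4,6-trihydroxyphenyl]methyl]-2,4-dihydroxy-6-methoxy-5-methylphenyl]butan-1-one | CCCC(=O)c1c(O)c(Cc2c(O)cc(O)c(Cc3c(O)c(C)c(OC)c(C(C)=O)c3O)c2O)c(O)c(C)c1OC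
F6 | step 15 | 1-[3-[(3-acetyl-2,6-dihydroxy-4-methoxy-5-methylphenyl)methyl]-5-[(3-butanoyl-2,6-dihydroxy-4-methoxy-5-methylphenyl)methyl]-2,4,6-trihydroxyphenyl]butan-1-iminium chloride | CCCC(=[NH2+])c1c(O)c(Cc2c(O)c(C)c(OC)c(C(C)=O)c2O)c(O)c(Cc2c(O)c(C)c(OC)c(C(=O)CCC)c2O)c1O.[Cl-]
F7 | step 10 | 1-[3-[(3-acetyl-2,6-dihydroxy-4-methoxy-5-methylphenyl)methyl]-2,4,6-tris(benzyloxy)phenyl]butan-1-one | CCCC(=O)c1c(OCc2ccccc2)cc(OCc2ccccc2)c(Cc2c(O)c(C)c(OC)c(C(C)=O)c2O)c1OCc1ccccc1
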